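## The problem

Gentiside C (17) is the ester of 2,3-dihydroxybenzoic acid with (S)-14-methylhexadecan-1-ol. It has one benzene ring, no other ring, and a sixteen-carbon chain (numbered from the O-bearing C1) whose only branch is the methyl group at C14. C14 is the only stereocentre, so nothing in the molecule can direct its formation. Once the chain is complete it carries only methyl, ethyl and a long alkyl group, so its purity can then be neither raised by crystallisation nor corrected by separating diastereomers. It must therefore be set by an external chiral agent while the material is still small and functionalised, and then carried through untouched. Two processes could erase it later: passage through an intermediate whose two arms at C14 bear the same end group, and migration of a double bond into C13=C14 during a hydrogenation. The catechol is easily oxidised in basic aerobic media and its aryl ester survives neither hydride reagents nor ylides, so the aromatic part is attached last. The enabling feature is that C14, its methyl group, C13 and C15 form the middle of a 3-methylpentane unit ending at C12 and C16. With both ends at the carboxyl level this is 3-methylglutaric acid, whose C3 is prochiral, so one hydrolase acting on one of two enantiotopic ester groups creates C14.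

## Retrosynthesis

**Ester, alkyl C1–O bond.** Target 17 is cut at the alkyl C1–O bond into (S)-1-bromo-14-methylhexadecane 15 and 2,3-dihydroxybenzoic acid 16. The neighbouring acyl C–O cut would need an activated dihydroxybenzoyl donor with masked phenols, which costs protection and deprotection steps. The alkyl–O cut uses the acidity gap between the carboxyl group (pKa about 3) and the phenols (about 10 and above). The forward reaction must alkylate the carboxylate only. 16 is a cheap catalogue compound, so all remaining effort lies in 15.

**C1–Br and C11=C12, no skeletal bond.** Bromide 15 is traced to silyl ether 14, and 14 to its 11,12-unsaturated precursor 13. Going directly from silyl ether to bromide saves a separate deprotection. The hydrogenation must saturate C11=C12 without letting the double bond walk toward C14. Platinum is chosen over palladium for that reason.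

**C16–O.** The methyl terminus C16 of 13 is traced to the tosylate 12 and the primary alcohol 11. This is the final stage of taking one glutarate carboxyl carbon down to CH3. Doing it after the chain is joined keeps every intermediate non-volatile. The forward reaction is an SN2 hydride displacement at an unhindered primary carbon, which a silyl ether and an isolated alkene tolerate.

**C11=C12.** Alcohol 11 is cut at the double bond into lactol 6 and phosphonium salt 9, which reacts through ylide 10.
- Against a C12–C13 cut: that would discard a glutarate carbon.
- Against an sp3–sp3 coupling at C11–C12: that would force the C16 deoxygenation onto a volatile six-carbon piece first.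
- For the lactol: it presents C12 as a masked aldehyde and C16 as a free hydroxyl in one unprotected compound, so the two arms stay distinct. The open form has C14 β to the aldehyde, so base cannot epimerise it.
- Salt 9 comes from 11-bromoundecan-1-ol 7 through silyl ether 8. The cheap fragment is the one used in excess.

**Redox differentiation of the arms.** Lactol 6 comes from lactone 5 by partial reduction. Lactone 5 comes from half-ester 3 by reducing only the ester arm; the hydroxy acid 4 closes spontaneously. The carbonyl of 5 is then the former acid carbon (C12) and its CH2O the former ester carbon (C16), which is the assignment the S configuration requires. No bond at the stereocentre is touched from 3 to 17. The descriptor changes (R in 3, S in 4–6, R in 11 and 12, S from 13 on) only because the ranking of the two arms changes.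

**Desymmetrisation.** Half-ester 3 is traced to dimethyl 3-methylglutarate 2, and 2 to 3-methylglutaric acid 1. No skeletal bond is cut; the simplification is the loss of the only stereocentre. The forward step must discriminate the two enantiotopic CH2CO2CH3 groups and stop after one hydrolysis. Either sense of discrimination would be usable, because the arm that is reduced first can be chosen. With the R half-ester the ester arm becomes ethyl.

## Roads not taken

**Alternative 1: catechol by directed C–H oxygenation.** The cut is the aryl C3–O bond. (S)-14-Methylhexadecyl salicylate A1 would be converted into its di-tert-butylsilanol ether A2. Pd(OPiv)2 with PhI(OAc)2 would oxygenate the ortho C–H, and the new oxygen would close onto silicon to give the benzodioxasilole A3. Fluoride would then release the catechol.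
- Merits: the position is unambiguous, since C3 is the only free site ortho to the phenol oxygen. The catechol stays masked until the last step; in that respect it is better than the chosen end-game, which exposes a free catechol to warm bicarbonate.
- Weak points: the 2,3-dioxygenation pattern can be bought in 16, so three steps are spent on one C–O bond. The arene of A1 is deactivated by the ester, and its phenol is flanked and hydrogen-bonded by it; bulky silylation and palladation should both be slower than for simple phenols. Above all, it does nothing for C14 or the chain, which must still come from another approach.
- Comparison: the chosen plan addresses the real difficulty, and answers the catechol concern with an alkylation in which the phenols stay protonated.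

**Alternative 2: asymmetric ethylalumination.** The cut is C14–C15, made together with the stereocentre. Et3Al would add to the silyl ether A4 of pentadec-14-en-1-ol under bis(1-neomenthylindenyl)zirconium dichloride catalysis, and protonolysis of the C–Al bond would leave the methyl group. The product A5 is identical with compound 14.
- Merits: one catalytic step forms the bond and the stereocentre on an almost finished chain, and only two steps would remain. Even with a short chain extension to make A4, this road is several steps shorter than the chosen one. The chosen plan cannot match that.
- Weak points: Et3Al carries β-hydrogens, so hydrometalation and cyclic carbometalation compete. Selectivity for plain 1-alkenes in this reaction class is typically good but not complete. A5 is an oil with no functional group near C14, so it cannot be enriched. The usual remedy, oxidising the C–Al bond to an alcohol for enzymatic enrichment, is excluded because protonolysis is needed here.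
- Comparison: the chosen plan creates the stereocentre in a small carboxylic acid 3, where the purity can be measured and raised through a crystalline amine salt before any chain is attached. It uses an enzyme in water instead of a pyrophoric alane and a costly zirconocene.

**Alternative 3: mixed Kolbe electrolysis.** The cut is C11–C12. Co-electrolysis of (S)-4-methylhexanoic acid A6 with excess monomethyl dodecanedioate A7 at a platinum anode would expel CO2 from both, and the two primary radicals would combine to methyl (S)-14-methylhexadecanoate A8. Reduction and esterification would follow.
- Merits: the bond formed is saturated, so there is no hydrogenation and no migration risk. No protecting group is needed, and C14 sits β to the radical carbon and is untouched. The stereocentre is bought from the chiral pool. Even counting a short homologation to make A6, the route is shorter than the chosen one. On step count and on confidence in configuration it is at least as good.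
- Weak points: radical combination is statistical, so both symmetric dimers accompany A8. A7 must be used in large excess, the yield on the valuable acid A6 is inherently limited, and an electrolysis cell is required.
- Comparison: the chosen plan forms each bond selectively between two defined partners in ordinary glassware. It makes the stereocentre catalytically from an achiral six-carbon diacid, and gives access to either enantiomer by changing which arm is reduced.

Key step: step 2

Assumption: the esterase is taken to hydrolyse the pro-S ester group of 2, the sense established for 3-methylglutarate diesters; the configuration of 3 is to be confirmed on the first batch by correlation with lactone 5.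

## Route

Step 1
Reactants: 1 3-methylglutaric acid
Product: 2 dimethyl 3-methylglutarate
Conditions: MeOH (solvent), H2SO4 (cat.), reflux
Reagents that add atoms: methanol, CO
Why: Fischer esterification; excess methanol drives both carboxyl groups to the ester, and the achiral product raises no stereochemical issue.

Step 2
Reactants: 2 dimethyl 3-methylglutarate
Product: 3 (R)-5-methoxy-3-methyl-5-oxopentanoic acid
Conditions: pig liver esterase, 0.1 M KH2PO4/K2HPO4 buffer pH 7.0, MeOH (20% v/v), −10 °C, pH-stat with 1 M NaOH (1.0 equiv); then 2 M HCl to pH 2, EtOAc extraction
Reagents that add atoms: water, O
Why: The serine hydroxyl of the esterase's catalytic triad adds to one ester carbonyl of 2, methanol leaves, and water hydrolyses the acyl-enzyme to the carboxylate; the closest known reaction type is the esterase desymmetrisation of prochiral 3-substituted glutarate diesters, of which the 3-methyl compound is a standard substrate. No skeletal bond forms and no ring closes. The stereocentre (C3 of 3, later C14) arises only because one of two enantiotopic CH2CO2CH3 arms is hydrolysed, and the controlling element is the chiral active site: with the small 3-methyl group in the small hydrophobic pocket, only the pro-S ester reaches the serine, which leaves the R half-ester. Two selectivities are needed, discrimination between the enantiotopic groups and mono- against di-hydrolysis. The second is secured by the substrate, because the carboxylate formed is a poor esterase substrate and the titration is stopped at one equivalent of base. The first rests on the enzyme and is sharpened by low temperature and methanol co-solvent, both known to raise discrimination for small 3-alkyl groups. As a desymmetrisation the step can in principle convert all of 2 into one enantiomer, unlike a kinetic resolution. The purity reached here is final for the route, so it is to be determined on 3 (amide with an enantiopure 1-phenylethylamine) before material is committed, and 3 is not heated or distilled, since ester migration through the cyclic anhydride would racemise it.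

Step 3
Reactants: 3 (R)-5-methoxy-3-methyl-5-oxopentanoic acid
Product: 5 (S)-4-methyltetrahydro-2H-pyran-2-one, via (S)-5-hydroxy-3-methylpentanoic acid 4 (not isolated)
Conditions: LiBH4 (2 equiv), THF, 0 °C to reflux; then 2 M HCl to pH 1, rt, continuous extraction with CH2Cl2
Reagents that add atoms: none
Why: Chemoselective borohydride reduction: the first hydride equivalent turns the acid into its lithium carboxylate, which LiBH4 does not reduce, while the methyl ester goes to the primary alcohol, and acid then closes the six-membered lactone. The stereocentre is β to both carbonyl groups and cannot epimerise; its descriptor changes only through the new ranking of the arms.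

Step 4
Reactants: 5 (S)-4-methyltetrahydro-2H-pyran-2-one
Product: 6 (4S)-4-methyltetrahydro-2H-pyran-2-ol (mixture of anomers)
Conditions: i-Bu2AlH (1.1 equiv), CH2Cl2, −78 °C; aqueous potassium sodium tartrate (KNaC4H4O6) work-up
Reagents that add atoms: none
Why: Partial hydride reduction of a δ-lactone; the aluminium hemiacetal is stable at −78 °C and gives the lactol on hydrolysis, as is standard for six-membered lactones. The lactol is used crude because it is water-soluble and somewhat volatile.

Step 5
Reactants: 7 11-bromoundecan-1-ol
Product: 8 [(11-bromoundecyl)oxy](tert-butyl)dimethylsilane
Conditions: TBSCl, imidazole, CH2Cl2, 0 °C to rt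
Reagents that add atoms: tert-butyldimethylsilyl chloride, CC(C)(C)[Si](C)(C)Cl
Why: Standard silylation of a primary alcohol; the silyl ether tolerates the ylide base, sulfonylation, LiEt3BH and hydrogenation over platinum, and is later converted directly into the bromide.

Step 6
Reactants: 8 [(11-bromoundecyl)oxy](tert-butyl)dimethylsilane
Product: 9 {11-[(tert-butyldimethylsilyl)oxy]undecyl}triphenylphosphonium bromide
Conditions: PPh3 (1.1 equiv), MeCN, reflux
Reagents that add atoms: triphenylphosphine, c1ccc(cc1)P(c1ccccc1)c1ccccc1
Why: SN2 quaternisation of triphenylphosphine by an unhindered primary bromide, the usual preparation of ω-silyloxyalkyl phosphonium salts.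

Step 7
Reactants: 9 {11-[(tert-butyldimethylsilyl)oxy]undecyl}triphenylphosphonium bromide; 6 (4S)-4-methyltetrahydro-2H-pyran-2-ol
Product: 11 (3R,5Z)-16-[(tert-butyldimethylsilyl)oxy]-3-methylhexadec-5-en-1-ol, via 11-(tert-butyldimethylsilyloxy)undecylidenetriphenylphosphorane 10 (not isolated)
Conditions: 9 (2.2 equiv), NaN(SiMe3)2 (2.1 equiv), THF, −78 to 0 °C; then 6 (1.0 equiv), −78 °C to rt
Reagents that add atoms: none
Why: Wittig olefination of a lactol with a non-stabilised ylide, known for this very ring system: one equivalent of ylide deprotonates the lactol, the alkoxide opens to the hydroxy aldehyde, and a second equivalent forms the C11=C12 bond. The Z isomer should predominate but the geometry is irrelevant, and C14 is β to the aldehyde and is not at risk.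

Step 8
Reactants: 11 (3R,5Z)-16-[(tert-butyldimethylsilyl)oxy]-3-methylhexadec-5-en-1-ol
Product: 12 (3R,5Z)-16-[(tert-butyldimethylsilyl)oxy]-3-methylhexadec-5-en-1-yl 4-methylbenzenesulfonate
Conditions: TsCl, Et3N, DMAP (cat.), CH2Cl2, 0 °C to rt
Reagents that add atoms: 4-methylbenzenesulfonyl chloride, Cc1ccc(cc1)S(=O)(=O)Cl
Why: Routine sulfonylation of the only free hydroxyl group, the former ester carbon C16; the silyl ether and the alkene are inert.

Step 9
Reactants: 12 (3R,5Z)-16-[(tert-butyldimethylsilyl)oxy]-3-methylhexadec-5-en-1-yl 4-methylbenzenesulfonate
Product: 13 tert-butyldimethyl{[(11Z,14S)-14-methylhexadec-11-en-1-yl]oxy}silane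
Conditions: LiEt3BH (2.5 equiv), THF, 0 °C to rt
Reagents that add atoms: none
Why: SN2 displacement of a primary tosylate by hydride, for which LiEt3BH is the reagent of choice because it attacks carbon and not sulfur; this turns C16 into the methyl group and completes the ethyl arm without touching C14.

Step 10
Reactants: 13 tert-butyldimethyl{[(11Z,14S)-14-methylhexadec-11-en-1-yl]oxy}silane
Product: 14 tert-butyldimethyl{[(14S)-14-methylhexadecyl]oxy}silane
Conditions: H2 (1 atm), PtO2 (cat.), EtOAc, rt
Reagents that add atoms: none
Why: Heterogeneous catalytic hydrogenation of a 1,2-disubstituted alkene; platinum is chosen because it saturates with far less double-bond migration than palladium, so the alkene should not reach C13=C14, and the silyl ether is stable in neutral EtOAc.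

Step 11
Reactants: 14 tert-butyldimethyl{[(14S)-14-methylhexadecyl]oxy}silane
Product: 15 (S)-1-bromo-14-methylhexadecane
Conditions: Ph3PBr2 (1.3 equiv), CH2Cl2, 0 °C to rt
Reagents that add atoms: dibromotriphenylphosphorane, BrP(Br)(c1ccccc1)(c1ccccc1)c1ccccc1
Why: Known direct conversion of a primary silyl ether into the bromide (Appel-type): the ether oxygen attacks the bromophosphonium ion, bromide removes the silyl group, and a second bromide displaces Ph3P=O from C1 by SN2, thirteen atoms from the stereocentre.

Step 12
Reactants: 15 (S)-1-bromo-14-methylhexadecane; 16 2,3-dihydroxybenzoic acid
Product: 17 Gentiside C, (S)-14-methylhexadecyl 2,3-dihydroxybenzoate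
Conditions: 16 (1.5 equiv), KHCO3 (1.5 equiv), DMF, 60 °C, argon
Reagents that add atoms: none
Why: SN2 O-alkylation of a carboxylate by a primary bromide; bicarbonate deprotonates only the carboxylic acid and leaves both phenols protonated, so the ester forms without catechol protection, as is usual for alkyl esters of phenolic acids.

## Compound list

1 | 3-methylglutaric acid | CC(CC(=O)O)CC(=O)O | starting material
2 | dimethyl 3-methylglutarate | COC(=O)CC(C)CC(=O)OC | intermediate
3 | (R)-5-methoxy-3-methyl-5-oxopentanoic acid | COC(=O)C[C@H](C)CC(=O)O | intermediate
4 | (S)-5-hydroxy-3-methylpentanoic acid | OCC[C@H](C)CC(=O)O | intermediate (not isolated)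
5 | (S)-4-methyltetrahydro-2H-pyran-2-one | C[C@H]1CCOC(=O)C1 | intermediate
6 | (4S)-4-methyltetrahydro-2H-pyran-2-ol, anomer mixture | C[C@H]1CCOC(O)C1 | intermediate
7 | 11-bromoundecan-1-ol | OCCCCCCCCCCCBr | starting material
8 | [(11-bromoundecyl)oxy](tert-butyl)dimethylsilane | CC(C)(C)[Si](C)(C)OCCCCCCCCCCCBr | intermediate
9 | {11-[(tert-butyldimethylsilyl)oxy]undecyl}triphenylphosphonium bromide | CC(C)(C)[Si](C)(C)OCCCCCCCCCCC[P+](c1ccccc1)(c1ccccc1)c1ccccc1.[Br-] | intermediate
10 | 11-(tert-butyldimethylsilyloxy)undecylidenetriphenylphosphorane | CC(C)(C)[Si](C)(C)OCCCCCCCCCCC=P(c1ccccc1)(c1ccccc1)c1ccccc1 | intermediate (not isolated)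
11 | (3R,5Z)-16-[(tert-butyldimethylsilyl)oxy]-3-methylhexadec-5-en-1-ol | OCC[C@H](C)C/C=C\CCCCCCCCCCO[Si](C)(C)C(C)(C)C | intermediate
12 | (3R,5Z)-16-[(tert-butyldimethylsilyl)oxy]-3-methylhexadec-5-en-1-yl 4-methylbenzenesulfonate | Cc1ccc(cc1)S(=O)(=O)OCC[C@H](C)C/C=C\CCCCCCCCCCO[Si](C)(C)C(C)(C)C | intermediate
13 | tert-butyldimethyl{[(11Z,14S)-14-methylhexadec-11-en-1-yl]oxy}silane | CC[C@H](C)C/C=C\CCCCCCCCCCO[Si](C)(C)C(C)(C)C | intermediate
14 | tert-butyldimethyl{[(14S)-14-methylhexadecyl]oxy}silane | CC[C@H](C)CCCCCCCCCCCCCO[Si](C)(C)C(C)(C)C | intermediate
15 | (S)-1-bromo-14-methylhexadecane | CC[C@H](C)CCCCCCCCCCCCCBr | intermediate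
16 | 2,3-dihydroxybenzoic acid | OC(=O)c1cccc(O)c1O | starting material
17 | Gentiside C, (S)-14-methylhexadecyl 2,3-dihydroxybenzoate | CC[C@H](C)CCCCCCCCCCCCCOC(=O)c1cccc(O)c1O | target

## Step count and risks

Total: 12 steps. Longest linear sequence: 10 steps (steps 1, 2, 3, 4, 7, 8, 9, 10, 11, 12 from 1). Compound 2 is also a catalogue chemical, which would remove step 1.

**Step 2 (key step).** The likely failure is incomplete discrimination between the enantiotopic ester groups. Commercial esterase is a mixture of isoenzymes whose selectivity varies between batches, and no later compound can be enriched. The first remedy stays within the plan: crystallise a salt of 3 with an enantiopure amine before going on. The fallback drops the enzyme. It sets out from 1, which acetic anhydride at reflux dehydrates to 3-methylglutaric anhydride F1. F1 is then opened with methanol in toluene at low temperature under a cinchona alkaloid (the quinine or quinidine series, whichever pseudoenantiomer delivers the R half-ester). It rejoins the route at 3.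

**Step 7.** The likely failure is slow opening of the lactol alkoxide to the hydroxy aldehyde, so that ylide 10 is consumed by proton transfer and decomposition before it olefinates. The fallback sets out from 3 and uses an open-chain aldehyde:
- BH3·SMe2 in THF reduces the acid arm to give methyl (R)-5-hydroxy-3-methylpentanoate F2.
- F2 is oxidised at once, before it can lactonise, under Swern conditions to methyl (R)-3-methyl-5-oxopentanoate F3.
- Wittig reaction of F3 with a slight excess of 10 gives methyl (3R,5Z)-16-[(tert-butyldimethylsilyl)oxy]-3-methylhexadec-5-enoate F4.
- i-Bu2AlH in CH2Cl2 reduces the ester of F4 to the alcohol, which rejoins the route at 11.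

This is one step longer and also bypasses steps 3 and 4.

**Step 10.** The likely failure is migration of the double bond along the chain on the metal surface before saturation. Any material that passes through the C13=C14 alkene would lose its configuration at C14. The fallback replaces surface catalysis by diimide, generated from 2-nitrobenzenesulfonylhydrazide and Et3N in CH2Cl2 at rt. Diimide transfers both hydrogens in one concerted step without a metal hydride and cannot isomerise the alkene. It sets out from 13 and rejoins at 14; it makes no new compound (F0).

**Step 12.** The likely failures are competing alkylation at a phenolic oxygen, air oxidation of the catechol in warm basic DMF, and sluggish reaction of the hydrogen-bonded carboxylate. The fallback protects the catechol: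
- 16 is benzylated with benzyl bromide and K2CO3 in DMF to benzyl 2,3-bis(benzyloxy)benzoate F5.
- F5 is saponified with NaOH in aqueous MeOH to 2,3-bis(benzyloxy)benzoic acid F6.
- F6 is alkylated with 15 and Cs2CO3 in DMF to (S)-14-methylhexadecyl 2,3-bis(benzyloxy)benzoate F7.
- F7 is hydrogenolysed with H2 over Pd/C in EtOAc, which rejoins the route at 17. No alkene is present at this stage, so palladium is harmless to C14.

## Further compounds

F1 | step 2 | 3-methylglutaric anhydride (4-methyloxane-2,6-dione) | CC1CC(=O)OC(=O)C1
F2 | step 7 | methyl (R)-5-hydroxy-3-methylpentanoate | COC(=O)C[C@H](C)CCO
F3 | step 7 | methyl (R)-3-methyl-5-oxopentanoate | COC(=O)C[C@H](C)CC=O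
F4 | step 7 | methyl (3R,5Z)-16-[(tert-butyldimethylsilyl)oxy]-3-methylhexadec-5-enoate | COC(=O)C[C@H](C)C/C=C\CCCCCCCCCCO[Si](C)(C)C(C)(C)C
F0 | step 10 | none | none
F5 | step 12 | benzyl 2,3-bis(benzyloxy)benzoate | O=C(OCc1ccccc1)c1cccc(OCc2ccccc2)c1OCc1ccccc1
F6 | step 12 | 2,3-bis(benzyloxy)benzoic acid | OC(=O)c1cccc(OCc2ccccc2)c1OCc1ccccc1
F7 | step 12 | (S)-14-methylhexadecyl 2,3-bis(benzyloxy)benzoate | CC[C@H](C)CCCCCCCCCCCCCOC(=O)c1cccc(OCc2ccccc2)c1OCc1ccccc1
A1 | alternative 1 | (S)-14-methylhexadecyl 2-hydroxybenzoate | CC[C@H](C)CCCCCCCCCCCCCOC(=O)c1ccccc1O
A2 | alternative 1 | (S)-14-methylhexadecyl 2-{[di-tert-butyl(hydroxy)silyl]oxy}benzoate | CC[C@H](C)CCCCCCCCCCCCCOC(=O)c1ccccc1O[Si](O)(C(C)(C)C)C(C)(C)C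
A3 | alternative 1 | (S)-14-methylhexadecyl 2,2-di-tert-butyl-1,3,2-benzodioxasilole-4-carboxylate | CC[C@H](C)CCCCCCCCCCCCCOC(=O)c1cccc2O[Si](C(C)(C)C)(C(C)(C)C)Oc12
A4 | alternative 2 | tert-butyldimethyl(pentadec-14-en-1-yloxy)silane | C=CCCCCCCCCCCCCCO[Si](C)(C)C(C)(C)C
A5 | alternative 2 | tert-butyldimethyl{[(S)-14-methylhexadecyl]oxy}silane | CC[C@H](C)CCCCCCCCCCCCCO[Si](C)(C)C(C)(C)C
A6 | alternative 3 | (S)-4-methylhexanoic acid | CC[C@H](C)CCC(=O)O
A7 | alternative 3 | 12-methoxy-12-oxododecanoic acid (monomethyl dodecanedioate) | COC(=O)CCCCCCCCCCC(=O)O
A8 | alternative 3 | methyl (S)-14-methylhexadecanoate | CC[C@H](C)CCCCCCCCCCCCC(=O)OC
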